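**Retrosynthetic overview**

- Feature: ring A of the chromene (C4a, C5, C6, C7, C8, C8a) carries oxygen on C5, C7 and C8a (O1) in a 1,3,5 pattern and shares the C4a–C8a bond with the pyran ring. The pyran ring can be carried first as a 2,2-dimethyl-2,3-dihydropyran-4-one whose enone double bond becomes C4a–C8a, so C5 to C8 with O5, O7 and the C8 prenyl group come from one trioxygenated diene.
- Disconnection 1: C6–C(=O)Ar, by lithiation of C6 (the only free ring carbon, flanked by two MOM ethers), addition to a protected 4-hydroxybenzaldehyde and oxidation.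
- Disconnection 2: the C3=C4 double bond, from the C4 ketone of a chroman-4-one by reduction and dehydration.
- Disconnection 3: C8–C8a and C4a–C5, by [4+2] cycloaddition of a 4-prenylated 1-methoxy-1,3-bis(trimethylsilyloxy)diene to a 5-bromo-2,2-dimethyl-2,3-dihydropyran-4-one, then aromatisation by loss of HBr, methanol and the silyl groups.
- Ring order: the pyran ring first (aldol, then oxa-Michael closure), ring A second (cycloaddition); the 4-hydroxyphenyl ring is bought in.

Key step: step 7

Remark: the target is achiral. The silyl enol ether of step 2 is taken as an E/Z mixture and the sp3 intermediates of steps 6, 7, 9, 10 and 12 as racemates or diastereomer mixtures, so their SMILES show only the configuration that is defined.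

**Route**

Step 1
Reactants: 1 methyl acetoacetate; 2 prenyl bromide
Product: 4 methyl 7-methyl-3-oxooct-6-enoate, via sodium lithium dianion 3 (not isolated)
Conditions: NaH, THF, 0 °C; n-BuLi, 0 °C; 2, 0 °C to rt; 1 M HCl work-up
Reagents that add atoms: none
Why: gamma-alkylation of a beta-keto ester dianion, in which the terminal carbanion is the more reactive site and attacks the allylic bromide by SN2, so that the future C8 carbon receives the prenyl chain.

Step 2
Reactants: 4 methyl 7-methyl-3-oxooct-6-enoate
Product: 5 methyl 7-methyl-3-(trimethylsilyloxy)octa-2,6-dienoate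
Conditions: TMSCl, Et3N, hexane, rt
Reagents that add atoms: chlorotrimethylsilane, C[Si](C)(C)Cl
Why: O-silylation of the enolised beta-keto ester under amine base is the standard first stage of bis(silyloxy)diene preparation, and the enol ether geometry is of no consequence.

Step 3
Reactants: 5 methyl 7-methyl-3-(trimethylsilyloxy)octa-2,6-dienoate
Product: 7 (1Z,3Z)-1-methoxy-7-methyl-1,3-bis(trimethylsilyloxy)octa-1,3,6-triene, via lithium dienolate 6 (not isolated)
Conditions: LDA, THF, −78 °C; TMSCl, −78 °C to rt; pentane, filtration, used crude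
Reagents that add atoms: chlorotrimethylsilane, C[Si](C)(C)Cl
Why: gamma-deprotonation of the beta-silyloxy enoate gives the extended ester dienolate, which is silylated on oxygen to the ketene acetal (standard second stage of the diene preparation).

Step 4
Reactants: 8 (E)-4-methoxybut-3-en-2-one
Product: 10 (E)-5-hydroxy-1-methoxy-5-methylhex-1-en-3-one, via lithium enolate 9 (not isolated)
Conditions: LiHMDS, THF, −78 °C; acetone; AcOH, −78 °C
Reagents that add atoms: acetone, CC(C)=O
Why: kinetic enolisation of the methyl ketone and aldol addition to acetone, with low temperature and an acidic quench to hold back retro-aldol cleavage.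

Step 5
Reactants: 10 (E)-5-hydroxy-1-methoxy-5-methylhex-1-en-3-one
Product: 11 2,2-dimethyl-2,3-dihydro-4H-pyran-4-one
Conditions: TFA (cat.), CH2Cl2, rt
Reagents that add atoms: none
Why: acid-catalysed 6-endo oxa-Michael addition of the tertiary hydroxyl to the beta-methoxy enone and loss of methanol (addition–elimination) closes the dihydropyranone.

Step 6
Reactants: 11 2,2-dimethyl-2,3-dihydro-4H-pyran-4-one
Product: 13 5-bromo-2,2-dimethyl-2,3-dihydro-4H-pyran-4-one, via dibromide 12 (not isolated)
Conditions: Br2, CH2Cl2, 0 °C; then Et3N, 0 °C to rt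
Reagents that add atoms: bromine, BrBr
Why: bromine adds across the enol ether double bond and Et3N removes the acidic C5 proton with loss of the C6 bromide (E1cB), the usual bromination–dehydrobromination route to alpha-bromo enones.

Step 7
Reactants: 7 (1Z,3Z)-1-methoxy-7-methyl-1,3-bis(trimethylsilyloxy)octa-1,3,6-triene; 13 5-bromo-2,2-dimethyl-2,3-dihydro-4H-pyran-4-one
Product: 16 5,7-dihydroxy-2,2-dimethyl-8-(3-methylbut-2-enyl)chroman-4-one, via cis-fused bromo cycloadduct 14 (not isolated), via dehydrobrominated dienyl ketal 15 (not isolated)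
Conditions: 7 (2.5 equiv), CH2Cl2, 13 kbar, 30 °C; then DBU, 0 to 40 °C; then 1 M HCl, THF, rt
Reagents that add atoms: none
Why: Proposed new method: the electron-rich diene 7 (largest HOMO coefficient at C4, the terminus carrying the prenyl chain) and the bromo enone 13 (largest LUMO coefficient at C6, the oxygen-bearing beta carbon) should combine in a normal-demand, strongly asynchronous Diels–Alder reaction in which C8–C8a forms ahead of C4a–C5, and 13 kbar is applied because the large negative activation volume of a [4+2] cycloaddition can make up for the low electrophilicity of a vinylogous ester without a Lewis acid, which would turn the reaction into an ionic Michael addition followed by loss of O1. The closest known reaction type is the regiospecific phenol synthesis from 1-alkoxy-1,3-bis(silyloxy)dienes and 2-halo-1,4-quinones or 2-halo enones, where the halogen makes the dienophile an alkyne equivalent; a 5-bromo-2,3-dihydropyran-4-one has not been shown to play this part. Ring A is closed as a six-membered carbocycle by suprafacial [4+2] addition across C5=C6 of 13, which gives the cis-fused adduct 14; its four stereocentres need no control because C4a, C5, C8 and C8a all become sp2. DBU then takes out HBr across C4a–C8a to give the vinylogous ester 15 (H and Br are cis, so this is a syn elimination and is driven by warming), and aqueous acid ionises the C5 mixed ketal with loss of methanol, C8–H is lost to aromatise ring A and the two aryl silyl ethers are hydrolysed, which leaves phenol 16. The step needs head-to-tail regiochemistry, which the matched polarity of C4 of 7 and C6 of 13 secures, and retention of O1, which the C4a bromide secures by supplying the unsaturation that could otherwise come only from beta-elimination of O1, helped by keeping O7 silylated until HBr has gone so that no C8 enolate can expel O1.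

Step 8
Reactants: 16 5,7-dihydroxy-2,2-dimethyl-8-(3-methylbut-2-enyl)chroman-4-one
Product: 17 5,7-bis(methoxymethoxy)-2,2-dimethyl-8-(3-methylbut-2-enyl)chroman-4-one
Conditions: NaH (2.4 equiv), MOMCl (2.6 equiv), DMF, 0 °C to rt
Reagents that add atoms: chloromethyl methyl ether, COCCl
Why: O-alkylation of both phenoxides (Williamson type), with NaH chosen because the C5 hydroxyl is hydrogen-bonded to the C4 carbonyl and is sluggish under amine bases, while the far less acidic C3 methylene is left alone.

Step 9
Reactants: 17 5,7-bis(methoxymethoxy)-2,2-dimethyl-8-(3-methylbut-2-enyl)chroman-4-one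
Product: 18 5,7-bis(methoxymethoxy)-2,2-dimethyl-8-(3-methylbut-2-enyl)chroman-4-ol
Conditions: NaBH4, MeOH/THF, 0 °C to rt
Reagents that add atoms: none
Why: borohydride reduction of the aryl ketone, in which the new C4 stereocentre forms as a racemate and is removed in step 10.

Step 10
Reactants: 18 5,7-bis(methoxymethoxy)-2,2-dimethyl-8-(3-methylbut-2-enyl)chroman-4-ol
Product: 20 5,7-bis(methoxymethoxy)-2,2-dimethyl-8-(3-methylbut-2-enyl)-2H-chromene, via benzylic mesylate 19 (not isolated)
Conditions: MsCl, Et3N, CH2Cl2, 0 °C to rt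
Reagents that add atoms: none
Why: mesylation and E1-type elimination through a benzylic cation stabilised by O1 and the C5 and C7 oxygens should give the 2H-chromene under basic conditions that spare the MOM ethers and the prenyl group.

Step 11
Reactants: 21 4-hydroxybenzaldehyde
Product: 22 4-(methoxymethoxy)benzaldehyde
Conditions: MOMCl, i-Pr2NEt, CH2Cl2, 0 °C to rt
Reagents that add atoms: chloromethyl methyl ether, COCCl
Why: routine O-alkylation of a phenol with MOMCl under amine base.

Step 12
Reactants: 20 5,7-bis(methoxymethoxy)-2,2-dimethyl-8-(3-methylbut-2-enyl)-2H-chromene; 22 4-(methoxymethoxy)benzaldehyde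
Product: 24 [5,7-bis(methoxymethoxy)-2,2-dimethyl-8-(3-methylbut-2-enyl)-2H-chromen-6-yl][4-(methoxymethoxy)phenyl]methanol, via C6 aryllithium 23 (not isolated)
Conditions: n-BuLi, THF, 0 °C; then 22, −78 to 0 °C; H2O
Reagents that add atoms: none
Why: directed ortho-metalation at C6, the only aromatic C–H and one flanked by two coordinating MOM ethers, followed by 1,2-addition of the aryllithium to the aldehyde, the racemic carbinol centre being oxidised away in step 13.

Step 13
Reactants: 24 [5,7-bis(methoxymethoxy)-2,2-dimethyl-8-(3-methylbut-2-enyl)-2H-chromen-6-yl][4-(methoxymethoxy)phenyl]methanol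
Product: 25 [5,7-bis(methoxymethoxy)-2,2-dimethyl-8-(3-methylbut-2-enyl)-2H-chromen-6-yl][4-(methoxymethoxy)phenyl]methanone
Conditions: IBX, DMSO, rt
Reagents that add atoms: none
Why: IBX oxidation of a diaryl carbinol to the benzophenone, to which the alkenes and MOM ethers are inert.

Step 14
Reactants: 25 [5,7-bis(methoxymethoxy)-2,2-dimethyl-8-(3-methylbut-2-enyl)-2H-chromen-6-yl][4-(methoxymethoxy)phenyl]methanone
Product: 26 vismiaphenone E
Conditions: 3 M HCl (aq), MeOH, rt to 40 °C
Reagents that add atoms: none
Why: acid-catalysed acetal exchange with methanol removes the three MOM groups, the two next to the benzoyl carbonyl being activated by chelation, and the mild temperature is chosen to spare the prenyl group and the chromene.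

**Compound list**

1 | methyl acetoacetate | COC(=O)CC(C)=O | starting material
2 | prenyl bromide (1-bromo-3-methylbut-2-ene) | CC(C)=CCBr | starting material
3 | sodium lithium 1-methoxybuta-1,3-diene-1,3-diolate (dianion of 1) | C=C([O-])C=C([O-])OC.[Li+].[Na+] | intermediate
4 | methyl 7-methyl-3-oxooct-6-enoate | COC(=O)CC(=O)CCC=C(C)C | intermediate
5 | methyl 7-methyl-3-(trimethylsilyloxy)octa-2,6-dienoate (E/Z mixture at C2) | COC(=O)C=C(CCC=C(C)C)O[Si](C)(C)C | intermediate
6 | lithium 1-methoxy-7-methyl-3-(trimethylsilyloxy)octa-1,3,6-trien-1-olate | [Li+].CO/C([O-])=C/C(O[Si](C)(C)C)=C/CC=C(C)C | intermediate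
7 | (1Z,3Z)-1-methoxy-7-methyl-1,3-bis(trimethylsilyloxy)octa-1,3,6-triene | CO/C(O[Si](C)(C)C)=C/C(O[Si](C)(C)C)=C/CC=C(C)C | intermediate
8 | (E)-4-methoxybut-3-en-2-one | CO/C=C/C(C)=O | starting material
9 | lithium (3E)-4-methoxybuta-1,3-dien-2-olate | [Li+].CO/C=C/C([O-])=C | intermediate
10 | (E)-5-hydroxy-1-methoxy-5-methylhex-1-en-3-one | CO/C=C/C(=O)CC(C)(C)O | intermediate
11 | 2,2-dimethyl-2,3-dihydro-4H-pyran-4-one | CC1(C)CC(=O)C=CO1 | intermediate
12 | 5,6-dibromo-2,2-dimethyltetrahydro-4H-pyran-4-one (diastereomer mixture) | CC1(C)CC(=O)C(Br)C(Br)O1 | intermediate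
13 | 5-bromo-2,2-dimethyl-2,3-dihydro-4H-pyran-4-one | CC1(C)CC(=O)C(Br)=CO1 | intermediate
14 | 4a-bromo-5-methoxy-2,2-dimethyl-8-(3-methylbut-2-enyl)-5,7-bis(trimethylsilyloxy)-2,3,4a,5,8,8a-hexahydro-4H-chromen-4-one (cis-fused, racemic, epimer mixture at C5 and C8) | CC1(C)CC(=O)[C@]2(Br)C(OC)(O[Si](C)(C)C)C=C(O[Si](C)(C)C)C(CC=C(C)C)[C@@H]2O1 | intermediate
15 | 5-methoxy-2,2-dimethyl-8-(3-methylbut-2-enyl)-5,7-bis(trimethylsilyloxy)-2,3,5,8-tetrahydro-4H-chromen-4-one (diastereomer mixture) | COC1(O[Si](C)(C)C)C=C(O[Si](C)(C)C)C(CC=C(C)C)C2=C1C(=O)CC(C)(C)O2 | intermediate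
16 | 5,7-dihydroxy-2,2-dimethyl-8-(3-methylbut-2-enyl)chroman-4-one | CC(C)=CCc1c(O)cc(O)c2C(=O)CC(C)(C)Oc12 | intermediate
17 | 5,7-bis(methoxymethoxy)-2,2-dimethyl-8-(3-methylbut-2-enyl)chroman-4-one | CC(C)=CCc1c(OCOC)cc(OCOC)c2C(=O)CC(C)(C)Oc12 | intermediate
18 | 5,7-bis(methoxymethoxy)-2,2-dimethyl-8-(3-methylbut-2-enyl)chroman-4-ol (racemic) | CC(C)=CCc1c(OCOC)cc(OCOC)c2C(O)CC(C)(C)Oc12 | intermediate
19 | 5,7-bis(methoxymethoxy)-2,2-dimethyl-8-(3-methylbut-2-enyl)chroman-4-yl methanesulfonate (racemic) | CC(C)=CCc1c(OCOC)cc(OCOC)c2C(OS(C)(=O)=O)CC(C)(C)Oc12 | intermediate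
20 | 5,7-bis(methoxymethoxy)-2,2-dimethyl-8-(3-methylbut-2-enyl)-2H-chromene | CC(C)=CCc1c(OCOC)cc(OCOC)c2C=CC(C)(C)Oc12 | intermediate
21 | 4-hydroxybenzaldehyde | O=Cc1ccc(O)cc1 | starting material
22 | 4-(methoxymethoxy)benzaldehyde | COCOc1ccc(C=O)cc1 | intermediate
23 | [5,7-bis(methoxymethoxy)-2,2-dimethyl-8-(3-methylbut-2-enyl)-2H-chromen-6-yl]lithium | [Li]c1c(OCOC)c2C=CC(C)(C)Oc2c(CC=C(C)C)c1OCOC | intermediate
24 | [5,7-bis(methoxymethoxy)-2,2-dimethyl-8-(3-methylbut-2-enyl)-2H-chromen-6-yl][4-(methoxymethoxy)phenyl]methanol (racemic) | COCOc1ccc(cc1)C(O)c1c(OCOC)c2C=CC(C)(C)Oc2c(CC=C(C)C)c1OCOC | intermediate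
25 | [5,7-bis(methoxymethoxy)-2,2-dimethyl-8-(3-methylbut-2-enyl)-2H-chromen-6-yl][4-(methoxymethoxy)phenyl]methanone | COCOc1ccc(cc1)C(=O)c1c(OCOC)c2C=CC(C)(C)Oc2c(CC=C(C)C)c1OCOC | intermediate
26 | vismiaphenone E, [5,7-dihydroxy-2,2-dimethyl-8-(3-methylbut-2-enyl)-2H-chromen-6-yl](4-hydroxyphenyl)methanone | CC(C)=CCc1c(O)c(C(=O)c2ccc(O)cc2)c(O)c2c1OC(C)(C)C=C2 | target

**Step count and risks**

Total step count: 14.
Longest linear sequence: 10 steps (4, 5, 6, 7, 8, 9, 10, 12, 13, 14; the diene branch 1, 2, 3 is of equal length up to step 7).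

Steps most likely to fail:

1. Step 7 (key step).
 - What may go wrong: the cycloaddition may not take place with so deactivated a dienophile even under pressure. The diene may instead add in Michael fashion and close through the C6 carbon of its keto ester chain onto the C4 carbonyl, with expulsion of O1. The syn elimination of HBr may be slow enough that bromine is passed on as an electrophile to an enol, after which O1 is lost on aromatisation.
 - Fallback (known chemistry, ring A bought in as phloroglucinol): it sets out from prenyl bromide 2 and comes back at 17. Commercial phloroglucinol and 3-methylbut-2-enoic acid in MeSO3H/P2O5 at 70 °C (Friedel–Crafts acylation, then oxa-Michael closure) should give 5,7-dihydroxy-2,2-dimethylchroman-4-one F1. MOMCl and i-Pr2NEt in CH2Cl2 at 0 °C protect the non-chelated C7 hydroxyl and give 5-hydroxy-7-(methoxymethoxy)-2,2-dimethylchroman-4-one F2. Compound 2 with K2CO3 in DMF alkylates the C5 hydroxyl to 7-(methoxymethoxy)-2,2-dimethyl-5-(3-methylbut-2-enyloxy)chroman-4-one F3. Eu(fod)3 (cat.) in CHCl3 at 60 °C should bring about Claisen rearrangement to C6 and Cope rearrangement on to C8, giving 5-hydroxy-7-(methoxymethoxy)-2,2-dimethyl-8-(3-methylbut-2-enyl)chroman-4-one F4. NaH and MOMCl as in step 8 then give 17.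

2. Step 14.
 - What may go wrong: the acid needed for the MOM ether para to the carbonyl may also protonate the prenyl double bond, which then cyclises onto the freed C7 phenol, or it may hydrate or ionise the chromene.
 - Fallback (fluoride-labile group on the hydroxyphenyl ring, so that only the chelation-activated MOM ethers need acid): it sets out from 20 and 21 and comes back at 26. Compound 21 with TBSCl and imidazole in DMF gives 4-(tert-butyldimethylsilyloxy)benzaldehyde F5. Aryllithium 23, made from 20 as in step 12, adds to it to give [5,7-bis(methoxymethoxy)-2,2-dimethyl-8-(3-methylbut-2-enyl)-2H-chromen-6-yl][4-(tert-butyldimethylsilyloxy)phenyl]methanol F6. IBX in DMSO oxidises this to [5,7-bis(methoxymethoxy)-2,2-dimethyl-8-(3-methylbut-2-enyl)-2H-chromen-6-yl][4-(tert-butyldimethylsilyloxy)phenyl]methanone F7. TBAF in THF at 0 °C removes the silyl group and gives [5,7-bis(methoxymethoxy)-2,2-dimethyl-8-(3-methylbut-2-enyl)-2H-chromen-6-yl](4-hydroxyphenyl)methanone F8. The two remaining MOM ethers, both ortho to the carbonyl, should then fall to PPTS in MeOH at 40 °C, giving 26.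

3. Step 10.
 - What may go wrong: the benzylic cation formed on ionisation of mesylate 19 is stabilised by three oxygens and may be trapped by chloride or by the electron-rich chromene already formed (dimerisation), and the ammonium salts may start to cleave a MOM ether.
 - Fallback (no cation, no chromanol): it sets out from 17 and comes back at 20. KHMDS and PhNTf2 in THF at −78 °C convert the ketone into 5,7-bis(methoxymethoxy)-2,2-dimethyl-8-(3-methylbut-2-enyl)-2H-chromen-4-yl trifluoromethanesulfonate F9. Pd(OAc)2 (cat.), PPh3, HCO2H and Et3N in DMF at 60 °C reduce the C–O bond (oxidative addition to zerovalent palladium formed in the flask, formate as the hydride source) and give 20.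

**Further compounds**

F1 | step 7 | 5,7-dihydroxy-2,2-dimethylchroman-4-one | CC1(C)CC(=O)c2c(O)cc(O)cc2O1
F2 | step 7 | 5-hydroxy-7-(methoxymethoxy)-2,2-dimethylchroman-4-one | COCOc1cc(O)c2C(=O)CC(C)(C)Oc2c1
F3 | step 7 | 7-(methoxymethoxy)-2,2-dimethyl-5-(3-methylbut-2-enyloxy)chroman-4-one | COCOc1cc(OCC=C(C)C)c2C(=O)CC(C)(C)Oc2c1
F4 | step 7 | 5-hydroxy-7-(methoxymethoxy)-2,2-dimethyl-8-(3-methylbut-2-enyl)chroman-4-one | COCOc1cc(O)c2C(=O)CC(C)(C)Oc2c1CC=C(C)C
F5 | step 14 | 4-(tert-butyldimethylsilyloxy)benzaldehyde | CC(C)(C)[Si](C)(C)Oc1ccc(C=O)cc1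
F6 | step 14 | [5,7-bis(methoxymethoxy)-2,2-dimethyl-8-(3-methylbut-2-enyl)-2H-chromen-6-yl][4-(tert-butyldimethylsilyloxy)phenyl]methanol (racemic) | CC(C)(C)[Si](C)(C)Oc1ccc(cc1)C(O)c1c(OCOC)c2C=CC(C)(C)Oc2c(CC=C(C)C)c1OCOC
F7 | step 14 | [5,7-bis(methoxymethoxy)-2,2-dimethyl-8-(3-methylbut-2-enyl)-2H-chromen-6-yl][4-(tert-butyldimethylsilyloxy)phenyl]methanone | CC(C)(C)[Si](C)(C)Oc1ccc(cc1)C(=O)c1c(OCOC)c2C=CC(C)(C)Oc2c(CC=C(C)C)c1OCOC
F8 | step 14 | [5,7-bis(methoxymethoxy)-2,2-dimethyl-8-(3-methylbut-2-enyl)-2H-chromen-6-yl](4-hydroxyphenyl)methanone | Oc1ccc(cc1)C(=O)c1c(OCOC)c2C=CC(C)(C)Oc2c(CC=C(C)C)c1OCOC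
F9 | step 10 | 5,7-bis(methoxymethoxy)-2,2-dimethyl-8-(3-methylbut-2-enyl)-2H-chromen-4-yl trifluoromethanesulfonate | CC(C)=CCc1c(OCOC)cc(OCOC)c2C(OS(=O)(=O)C(F)(F)F)=CC(C)(C)Oc12
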